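The biaryl bond C3'–C8 is never made by coupling; instead the central ring B is grown between the two halves. A Robinson annulation joins a keto-aldehyde carrying the daidzein ring A with an aryl vinyl ketone carrying the genistein ring A, forming C1'–C6' (Michael) and C2'=C3' (aldol) and closing ring B as a 2-aryl-4-alkylcyclohex-2-enone. This exploits the substitution of ring B: oxygen on C4', the hindered aryl (genistein C8) ortho on C3' and the daidzein C3 carbon para on C1'. Dehydrogenation turns the ketone into the 4'-hydroxyl; debenzylation, one acylation and two one-carbon ring closures then complete both chromones.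

Key step: step 8

Remark: the target SMILES carries no stereodescriptor, so the hindered biaryl axis C3'–C8 is treated as configurationally unassigned and no axial control is attempted.

Step 1
Reactants: 1 2-hydroxy-4,6-dimethoxybenzaldehyde
Product: 2 2-(benzyloxy)-4,6-dimethoxybenzaldehyde
Conditions: BnBr, K2CO3, DMF, 60 °C
Reagents that add atoms: benzyl bromide BrCc1ccccc1
Why: Williamson ether synthesis, in which the carbonate-generated phenoxide displaces bromide and thereby tags the one oxygen that must later become O1 of the genistein chromone, while the two methyl ethers mark the future 5- and 7-hydroxyls.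

Step 2
Reactants: 2 2-(benzyloxy)-4,6-dimethoxybenzaldehyde
Product: 4 2-[2-(benzyloxy)-4,6-dimethoxyphenyl]acetaldehyde, via methyl enol ether 3 (not isolated)
Conditions: Ph3P(CH2OCH3)Cl, KOtBu, THF, 0 °C to rt; then 2 M aq. HCl, THF, rt
Reagents that add atoms: (methoxymethyl)triphenylphosphonium chloride COC[P+](c1ccccc1)(c1ccccc1)c1ccccc1.[Cl-]; water O
Why: Wittig olefination with the methoxymethylene ylide gives the aryl enol ether, and dilute acid hydrolyses it (C-protonation, hydration, loss of methanol) to the one-carbon-homologated aldehyde without touching the aryl benzyl ether.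

Step 3
Reactants: 4 2-[2-(benzyloxy)-4,6-dimethoxyphenyl]acetaldehyde
Product: 5 racemic 1-[2-(benzyloxy)-4,6-dimethoxyphenyl]but-3-en-2-ol
Conditions: CH2=CHMgBr, THF, −78 °C
Reagents that add atoms: vinylmagnesium bromide C=C[Mg]Br
Why: Grignard 1,2-addition to the aldehyde, run cold so that addition outpaces enolisation of the arylacetaldehyde; the carbinol stereocentre forms as a racemate and is removed by the next oxidation.

Step 4
Reactants: 5 racemic 1-[2-(benzyloxy)-4,6-dimethoxyphenyl]but-3-en-2-ol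
Product: 6 1-[2-(benzyloxy)-4,6-dimethoxyphenyl]but-3-en-2-one
Conditions: Dess–Martin periodinane, pyridine, CH2Cl2, 0 °C; used at once
Reagents that add atoms: none
Why: Dess–Martin oxidation of the secondary allylic alcohol under buffered, non-basic conditions should give the enone without moving the double bond or enolising the benzylic methylene, and the sensitive vinyl ketone is taken directly into step 8.

Step 5
Reactants: 7 paeonol, 1-(2-hydroxy-4-methoxyphenyl)ethanone
Product: 8 1-[2-(benzyloxy)-4-methoxyphenyl]ethanone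
Conditions: BnBr, K2CO3, DMF, 60 °C
Reagents that add atoms: benzyl bromide BrCc1ccccc1
Why: Williamson ether synthesis on the hydrogen-bonded ortho-hydroxy ketone; the benzyl group marks the oxygen destined to be O1 of the daidzein chromone.

Step 6
Reactants: 8 1-[2-(benzyloxy)-4-methoxyphenyl]ethanone
Product: 10 1-[2-(benzyloxy)-4-methoxyphenyl]pent-4-en-1-one, via lithium enolate 9 (not isolated)
Conditions: LiN(i-Pr)2 (1.05 equiv), THF, −78 °C; then allyl bromide (1.0 equiv), −78 °C to 0 °C
Reagents that add atoms: allyl bromide C=CCBr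
Why: SN2 alkylation of the kinetic lithium enolate of the methyl ketone installs a chain whose terminal alkene is a masked aldehyde, and one equivalent of base and electrophile at low temperature limits double alkylation.

Step 7
Reactants: 10 1-[2-(benzyloxy)-4-methoxyphenyl]pent-4-en-1-one
Product: 12 4-[2-(benzyloxy)-4-methoxyphenyl]-4-oxobutanal, via ozonide 11 (not isolated)
Conditions: O3, CH2Cl2, −78 °C, stopped at consumption of the alkene; then PPh3, −78 °C to rt
Reagents that add atoms: ozone [O-][O+]=O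
Why: Ozonolysis (Criegee mechanism) of the terminal alkene followed by phosphine reduction of the ozonide gives the aldehyde, while the ketone-deactivated arene and the benzyl ether are spared if ozone is not used in excess.

Step 8
Reactants: 12 4-[2-(benzyloxy)-4-methoxyphenyl]-4-oxobutanal; 6 1-[2-(benzyloxy)-4,6-dimethoxyphenyl]but-3-en-2-one
Product: 14 racemic 2-[2-(benzyloxy)-4,6-dimethoxyphenyl]-4-{2-[2-(benzyloxy)-4-methoxyphenyl]-2-oxoethyl}cyclohex-2-en-1-one, via Michael adduct 13 (not isolated)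
Conditions: pyrrolidine (0.3 equiv), CH2Cl2, 0 °C to rt, 6 added slowly; then AcOH (1 equiv), 40 °C
Reagents that add atoms: none
Why: Pyrrolidine converts the aldehyde of 12 into an enamine whose β-carbon (future C1') adds to the terminal carbon of enone 6 (future C6'), and hydrolysis of the resulting iminium releases keto-aldehyde 13. With acetic acid present, pyrrolidinium acetate enolises the benzyl ketone at its benzylic carbon (future C3'), which attacks the aldehyde carbon (future C2') in a 6-(enolexo)-exo-trig aldol closure, and dehydration gives the conjugated 2-arylcyclohexenone, ring B. The closest known reaction type is the secondary-amine-catalysed Robinson annulation of α-unbranched aldehydes with vinyl ketones to 4-substituted cyclohex-2-enones. The only new stereocentre, C4 of the cyclohexenone (C1'), is set without control by the achiral catalyst, so 14 is racemic, which is harmless because step 9 flattens this carbon. The selectivity needed is aldol closure between the benzylic carbon and the aldehyde: these are the most acidic methylene and the most electrophilic carbonyl, their pairing gives a six-membered ring ending in a styrene-type conjugated enone, and the aryl ketone is deactivated by its ortho and para alkoxy groups. Slow addition of 6 should limit its self-condensation, and a carboxylic acid in place of a strong acid should avoid furan formation from the 1,4-keto-aldehyde unit.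

Step 9
Reactants: 14 racemic 2-[2-(benzyloxy)-4,6-dimethoxyphenyl]-4-{2-[2-(benzyloxy)-4-methoxyphenyl]-2-oxoethyl}cyclohex-2-en-1-one
Product: 15 1-[2-(benzyloxy)-4-methoxyphenyl]-2-{3-[2-(benzyloxy)-4,6-dimethoxyphenyl]-4-hydroxyphenyl}ethanone
Conditions: Pd(OCOCF3)2 (5 mol %), 2-(dimethylamino)pyridine (10 mol %), TsOH (20 mol %), O2 (1 atm), DMSO, 80 °C
Reagents that add atoms: none
Why: Palladium-catalysed aerobic dehydrogenation of a cyclohexenone to a phenol, in which a divalent-palladium enolate at C6 undergoes β-hydride elimination to the cross-conjugated dienone that tautomerises to the phenol while O2 reoxidises the metal; the C1' stereocentre is erased and the ketone oxygen becomes the 4'-hydroxyl.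

Step 10
Reactants: 15 1-[2-(benzyloxy)-4-methoxyphenyl]-2-{3-[2-(benzyloxy)-4,6-dimethoxyphenyl]-4-hydroxyphenyl}ethanone
Product: 16 2-[4-hydroxy-3-(2-hydroxy-4,6-dimethoxyphenyl)phenyl]-1-(2-hydroxy-4-methoxyphenyl)ethanone
Conditions: H2 (1 atm), Pd/C (10% palladium on carbon), EtOAc/MeOH, rt
Reagents that add atoms: none
Why: Catalytic hydrogenolysis of the two aryl benzyl ethers under neutral conditions at one atmosphere, where the aryl ketone and the methyl ethers should not be reduced, frees exactly the two hydroxyls that will become the chromone ring oxygens.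

Step 11
Reactants: 16 2-[4-hydroxy-3-(2-hydroxy-4,6-dimethoxyphenyl)phenyl]-1-(2-hydroxy-4-methoxyphenyl)ethanone; 17 4-methoxyphenylacetic acid
Product: 19 8-[2-hydroxy-5-(7-methoxy-4-oxo-4H-chromen-3-yl)phenyl]-5,7-dimethoxy-3-(4-methoxyphenyl)-4H-chromen-4-one, via bis-deoxybenzoin 18 (not isolated)
Conditions: 17 (1.1 equiv), BF3·OEt2, 85 °C; then DMF, CH3SO2Cl, 70 °C; aq. NaOAc
Reagents that add atoms: N,N-dimethylformamide CN(C)C=O
Why: BF3-mediated Friedel–Crafts acylation should place the arylacetyl group on the most electron-rich ring ortho to its free hydroxyl (the product is held as a BF2 chelate, and the central para-alkylphenol and the acyl-deactivated ring are far less nucleophilic), after which the Vilsmeier-type iminium salt from DMF and CH3SO2Cl formylates both deoxybenzoin methylenes and each ortho-hydroxyl closes onto the new carbon with loss of dimethylamine, giving both isoflavone rings in one pot.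

Step 12
Reactants: 19 8-[2-hydroxy-5-(7-methoxy-4-oxo-4H-chromen-3-yl)phenyl]-5,7-dimethoxy-3-(4-methoxyphenyl)-4H-chromen-4-one
Product: 20 8-[2-hydroxy-5-(7-hydroxy-4-oxo-4H-chromen-3-yl)phenyl]-5,7-dihydroxy-3-(4-hydroxyphenyl)-4H-chromen-4-one
Conditions: BBr3 (excess), CH2Cl2, −78 °C to rt; then H2O
Reagents that add atoms: none
Why: Lewis-acid ether cleavage, in which BBr3 complexes each aryl methyl ether and bromide removes the methyl group by SN2, so excess reagent should free all four hydroxyls while the chromone rings and the biaryl bond stay inert.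

Compound list
1 | 2-hydroxy-4,6-dimethoxybenzaldehyde | COc1cc(O)c(C=O)c(OC)c1 | starting material
2 | 2-(benzyloxy)-4,6-dimethoxybenzaldehyde | COc1cc(OCc2ccccc2)c(C=O)c(OC)c1 | intermediate
3 | 1-(benzyloxy)-3,5-dimethoxy-2-(2-methoxyethenyl)benzene, E/Z mixture | COC=Cc1c(OCc2ccccc2)cc(OC)cc1OC | intermediate
4 | 2-[2-(benzyloxy)-4,6-dimethoxyphenyl]acetaldehyde | O=CCc1c(OCc2ccccc2)cc(OC)cc1OC | intermediate
5 | racemic 1-[2-(benzyloxy)-4,6-dimethoxyphenyl]but-3-en-2-ol | C=CC(O)Cc1c(OCc2ccccc2)cc(OC)cc1OC | intermediate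
6 | 1-[2-(benzyloxy)-4,6-dimethoxyphenyl]but-3-en-2-one | C=CC(=O)Cc1c(OCc2ccccc2)cc(OC)cc1OC | intermediate
7 | paeonol, 1-(2-hydroxy-4-methoxyphenyl)ethanone | CC(=O)c1ccc(OC)cc1O | starting material
8 | 1-[2-(benzyloxy)-4-methoxyphenyl]ethanone | CC(=O)c1ccc(OC)cc1OCc1ccccc1 | intermediate
9 | lithium enolate of 8, lithium 1-[2-(benzyloxy)-4-methoxyphenyl]ethenolate | [Li]OC(=C)c1ccc(OC)cc1OCc1ccccc1 | intermediate
10 | 1-[2-(benzyloxy)-4-methoxyphenyl]pent-4-en-1-one | C=CCCC(=O)c1ccc(OC)cc1OCc1ccccc1 | intermediate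
11 | racemic 1-[2-(benzyloxy)-4-methoxyphenyl]-3-(1,2,4-trioxolan-3-yl)propan-1-one (ozonide) | O=C(CCC1OCOO1)c1ccc(OC)cc1OCc1ccccc1 | intermediate
12 | 4-[2-(benzyloxy)-4-methoxyphenyl]-4-oxobutanal | O=CCCC(=O)c1ccc(OC)cc1OCc1ccccc1 | intermediate
13 | racemic 2-{2-[2-(benzyloxy)-4-methoxyphenyl]-2-oxoethyl}-6-[2-(benzyloxy)-4,6-dimethoxyphenyl]-5-oxohexanal | O=CC(CC(=O)c1ccc(OC)cc1OCc1ccccc1)CCC(=O)Cc1c(OCc2ccccc2)cc(OC)cc1OC | intermediate
14 | racemic 2-[2-(benzyloxy)-4,6-dimethoxyphenyl]-4-{2-[2-(benzyloxy)-4-methoxyphenyl]-2-oxoethyl}cyclohex-2-en-1-one | O=C1CCC(CC(=O)c2ccc(OC)cc2OCc2ccccc2)C=C1c1c(OCc2ccccc2)cc(OC)cc1OC | intermediate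
15 | 1-[2-(benzyloxy)-4-methoxyphenyl]-2-{3-[2-(benzyloxy)-4,6-dimethoxyphenyl]-4-hydroxyphenyl}ethanone | Oc1ccc(CC(=O)c2ccc(OC)cc2OCc2ccccc2)cc1-c1c(OCc2ccccc2)cc(OC)cc1OC | intermediate
16 | 2-[4-hydroxy-3-(2-hydroxy-4,6-dimethoxyphenyl)phenyl]-1-(2-hydroxy-4-methoxyphenyl)ethanone | Oc1ccc(CC(=O)c2ccc(OC)cc2O)cc1-c1c(O)cc(OC)cc1OC | intermediate
17 | 4-methoxyphenylacetic acid | COc1ccc(CC(=O)O)cc1 | starting material
18 | 1-{2-hydroxy-3-[2-hydroxy-5-(2-(2-hydroxy-4-methoxyphenyl)-2-oxoethyl)phenyl]-4,6-dimethoxyphenyl}-2-(4-methoxyphenyl)ethanone | Oc1ccc(CC(=O)c2ccc(OC)cc2O)cc1-c1c(O)c(C(=O)Cc2ccc(OC)cc2)c(OC)cc1OC | intermediate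
19 | 8-[2-hydroxy-5-(7-methoxy-4-oxo-4H-chromen-3-yl)phenyl]-5,7-dimethoxy-3-(4-methoxyphenyl)-4H-chromen-4-one | O=c1c(-c2ccc(O)c(-c3c(OC)cc(OC)c4c(=O)c(-c5ccc(OC)cc5)coc34)c2)coc2cc(OC)ccc12 | intermediate
20 | 8-[2-hydroxy-5-(7-hydroxy-4-oxo-4H-chromen-3-yl)phenyl]-5,7-dihydroxy-3-(4-hydroxyphenyl)-4H-chromen-4-one (CNP0500144.0) | O=c1c(-c2ccc(O)c(-c3c(O)cc(O)c4c(=O)c(-c5ccc(O)cc5)coc34)c2)coc2cc(O)ccc12 | target

Total step count: 12. Longest linear sequence: 9 steps (steps 1 to 4, then 8 to 12); the paeonol branch (steps 5 to 7) joins at step 8.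

Steps most likely to fail

Step 8. The vinyl ketone 6 may be consumed by self-condensation through its acidic benzylic methylene, or by amine-initiated polymerisation, faster than the enamine of 12 adds to it, so that ring closure does not keep pace. The fallback sets out from 4 and 12 and comes back at 15. It moves the aryl group onto the α-carbon of the acceptor, which then has no acidic methylene, and lets a methyl ketone close the ring. CH3MgBr adds to aldehyde 4 to give racemic 1-[2-(benzyloxy)-4,6-dimethoxyphenyl]propan-2-ol F1. Dess–Martin oxidation gives 1-[2-(benzyloxy)-4,6-dimethoxyphenyl]propan-2-one F2. Mannich-type methylenation at the benzylic carbon (paraformaldehyde, diisopropylammonium trifluoroacetate, THF, reflux) gives 3-[2-(benzyloxy)-4,6-dimethoxyphenyl]but-3-en-2-one F3. Pyrrolidine-catalysed Michael addition of 12 to F3, then aldol condensation of the methyl ketone with the aldehyde (AcOH, 40 °C), should give the isomeric enone 6-[2-(benzyloxy)-4,6-dimethoxyphenyl]-4-{2-[2-(benzyloxy)-4-methoxyphenyl]-2-oxoethyl}cyclohex-2-en-1-one F4. F4 carries the same oxygen, aryl and alkyl pattern on ring B, so the dehydrogenation conditions of step 9 convert it into phenol 15.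

Step 9. Formation of the palladium enolate may be slow beside the hindered 2-aryl group, and the deoxybenzoin methylene may be over-oxidised under O2 in hot DMSO. The fallback sets out from 14 and comes back at 15. It replaces catalytic dehydrogenation by hydride abstraction from a silyl dienol ether. Me3SiOSO2CF3 and Et3N (CH2Cl2, 0 °C) silylate both ketones to give 3-[2-(benzyloxy)-4,6-dimethoxyphenyl]-5-{2-[2-(benzyloxy)-4-methoxyphenyl]-2-(trimethylsilyloxy)ethenyl}-2-(trimethylsilyloxy)cyclohexa-1,3-diene F5. DDQ (1 equiv, CH2Cl2, 0 °C) aromatises the silyloxycyclohexadiene to 1-(benzyloxy)-2-{5-[2-(2-(benzyloxy)-4-methoxyphenyl)-2-(trimethylsilyloxy)ethenyl]-2-(trimethylsilyloxy)phenyl}-3,5-dimethoxybenzene F6. Dilute HCl in THF removes both silyl groups to give 15.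

Step 11. Acylation may go para to the hydroxyl of the dimethoxyphenol ring, or onto the oxygen or ortho-carbon of the free central phenol, and the one-pot closure may leave one ring open. The fallback sets out from 15 and comes back at 20. It caps the central phenol and separates acylation from ring closure.
- CH3I and K2CO3 in acetone give 1-[2-(benzyloxy)-4-methoxyphenyl]-2-{3-[2-(benzyloxy)-4,6-dimethoxyphenyl]-4-methoxyphenyl}ethanone F7.
- Hydrogenolysis (H2, Pd/C) gives 2-[3-(2-hydroxy-4,6-dimethoxyphenyl)-4-methoxyphenyl]-1-(2-hydroxy-4-methoxyphenyl)ethanone F8.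
- Acylation with 17 in BF3·OEt2 is stopped and purified at 1-{2-hydroxy-3-[5-(2-(2-hydroxy-4-methoxyphenyl)-2-oxoethyl)-2-methoxyphenyl]-4,6-dimethoxyphenyl}-2-(4-methoxyphenyl)ethanone F9.
- DMF dimethyl acetal (enaminone formation, then acid-mediated cyclisation) closes both rings to 5,7-dimethoxy-8-[2-methoxy-5-(7-methoxy-4-oxo-4H-chromen-3-yl)phenyl]-3-(4-methoxyphenyl)-4H-chromen-4-one F10.
- BBr3 cleaves all five methyl ethers to give 20.

Further compounds
F1 | step 8 | racemic 1-[2-(benzyloxy)-4,6-dimethoxyphenyl]propan-2-ol | CC(O)Cc1c(OCc2ccccc2)cc(OC)cc1OC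
F2 | step 8 | 1-[2-(benzyloxy)-4,6-dimethoxyphenyl]propan-2-one | CC(=O)Cc1c(OCc2ccccc2)cc(OC)cc1OC
F3 | step 8 | 3-[2-(benzyloxy)-4,6-dimethoxyphenyl]but-3-en-2-one | CC(=O)C(=C)c1c(OCc2ccccc2)cc(OC)cc1OC
F4 | step 8 | 6-[2-(benzyloxy)-4,6-dimethoxyphenyl]-4-{2-[2-(benzyloxy)-4-methoxyphenyl]-2-oxoethyl}cyclohex-2-en-1-one, racemic mixture of diastereomers | O=C1C=CC(CC(=O)c2ccc(OC)cc2OCc2ccccc2)CC1c1c(OCc2ccccc2)cc(OC)cc1OC
F5 | step 9 | 3-[2-(benzyloxy)-4,6-dimethoxyphenyl]-5-{2-[2-(benzyloxy)-4-methoxyphenyl]-2-(trimethylsilyloxy)ethenyl}-2-(trimethylsilyloxy)cyclohexa-1,3-diene, racemic, enol ether geometry unassigned | C[Si](C)(C)OC1=CCC(C=C(O[Si](C)(C)C)c2ccc(OC)cc2OCc2ccccc2)C=C1c1c(OCc2ccccc2)cc(OC)cc1OC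
F6 | step 9 | 1-(benzyloxy)-2-{5-[2-(2-(benzyloxy)-4-methoxyphenyl)-2-(trimethylsilyloxy)ethenyl]-2-(trimethylsilyloxy)phenyl}-3,5-dimethoxybenzene, enol ether geometry unassigned | C[Si](C)(C)Oc1ccc(C=C(O[Si](C)(C)C)c2ccc(OC)cc2OCc2ccccc2)cc1-c1c(OCc2ccccc2)cc(OC)cc1OC
F7 | step 11 | 1-[2-(benzyloxy)-4-methoxyphenyl]-2-{3-[2-(benzyloxy)-4,6-dimethoxyphenyl]-4-methoxyphenyl}ethanone | COc1ccc(CC(=O)c2ccc(OC)cc2OCc2ccccc2)cc1-c1c(OCc2ccccc2)cc(OC)cc1OC
F8 | step 11 | 2-[3-(2-hydroxy-4,6-dimethoxyphenyl)-4-methoxyphenyl]-1-(2-hydroxy-4-methoxyphenyl)ethanone | COc1ccc(CC(=O)c2ccc(OC)cc2O)cc1-c1c(O)cc(OC)cc1OC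
F9 | step 11 | 1-{2-hydroxy-3-[5-(2-(2-hydroxy-4-methoxyphenyl)-2-oxoethyl)-2-methoxyphenyl]-4,6-dimethoxyphenyl}-2-(4-methoxyphenyl)ethanone | COc1ccc(CC(=O)c2ccc(OC)cc2O)cc1-c1c(O)c(C(=O)Cc2ccc(OC)cc2)c(OC)cc1OC
F10 | step 11 | 5,7-dimethoxy-8-[2-methoxy-5-(7-methoxy-4-oxo-4H-chromen-3-yl)phenyl]-3-(4-methoxyphenyl)-4H-chromen-4-one | O=c1c(-c2ccc(OC)c(-c3c(OC)cc(OC)c4c(=O)c(-c5ccc(OC)cc5)coc34)c2)coc2cc(OC)ccc12
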